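**Assumptions (one line each):** Iridoid numbering is used throughout (C1 acylal carbon, O2, C3=C4 enol ether, C5–C9 ring carbons, C10 on C8, C11 on C4). The natural 1β-acylal configuration is assumed to come from anomeric and convex-face control.

## Retrosynthetic overview
1. Target ⇐ anodic C5–C6 dehydrogenation of the saturated acylal **14**; the 5,6-ene is made last.
2. **14** ⇐ aminal→acylal exchange of **13** ⇐ retro-Mannich/oxa-closure of the donor–acceptor cyclobutane **12** ⇐ photochemical [2+2] of cyclopentene **9** with enaminal **11**. This forms C9–C1 and C5–C4, i.e. the pyran ring, in one photochemical/ring-opening sequence.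
3. **9** ⇐ RCM of diene **8** ⇐ acetolysis of vinyl oxirane **7** ⇐ Felkin-controlled Corey–Chaykovsky on vinyl ketone **6** ⇐ (S)-hydroxy acid **3** ⇐ (R)-glycidol. C7 comes from glycidol; C8, C9 and C1 follow by substrate control.
4. Ring order: cyclopentene (RCM), then cyclobutane → dihydropyran (photocycloaddition and fragmentation), then the C5=C6 alkene.

## Route

**Step 1**
Reactants: 1 (R)-glycidol
Product: 2 (S)-pent-4-ene-1,2-diol
Conditions: CH2=CHMgBr (2.2 equiv), CuI (10 mol%), THF, −40 → 0 °C
Reagents that add atoms: vinylmagnesium bromide, C=C[Mg]Br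
Why: Cu(I)-catalysed Grignard opening of the terminal epoxide at its CH2 leaves the carbinol stereocentre untouched. This carbon becomes C7; R→S is a CIP label change only.

**Step 2**
Reactants: 2
Product: 3 (S)-2-hydroxypent-4-enoic acid
Conditions: TEMPO (5 mol%), NaClO2 (2 equiv), NaOCl (2 mol%), MeCN / pH 6.7 phosphate buffer, 35 °C
Reagents that add atoms: sodium chlorite, [Na+].[O-]Cl=O (oxygen source)
Why: Zhao–Grabowski oxidation is selective for the primary alcohol, and the buffered, non-basic medium does not epimerise the α-centre.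

**Step 3**
Reactants: 3
Product: 4 (S)-2-hydroxy-N-methoxy-N-methylpent-4-enamide
Conditions: MeNHOMe·HCl, EDC·HCl, HOBt, Et3N, CH2Cl2, 0 °C → rt
Reagents that add atoms: N,O-dimethylhydroxylamine, CNOC
Why: Carbodiimide amide coupling gives the Weinreb amide.

**Step 4**
Reactants: 4
Product: 5 (S)-1-[methoxy(methyl)amino]-1-oxopent-4-en-2-yl 3-methylbutanoate
Conditions: iPrCH2COCl, pyridine, DMAP (cat.), CH2Cl2, 0 °C
Reagents that add atoms: isovaleryl chloride, CC(C)CC(=O)Cl
Why: O-Acylation installs the C7 isovalerate in its final form.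

**Step 5**
Reactants: 5
Product: 6 (S)-3-oxohepta-1,6-dien-4-yl 3-methylbutanoate
Conditions: CH2=CHMgBr (1.1 equiv), THF, −78 °C
Reagents that add atoms: vinylmagnesium bromide, C=C[Mg]Br
Why: Weinreb ketone synthesis; the chelated tetrahedral intermediate prevents over-addition and the ester survives at −78 °C. The vinyl group becomes C9=C1.

**Step 6**
Reactants: 6
Product: 7 (S)-1-[(R)-2-vinyloxiran-2-yl]but-3-en-1-yl 3-methylbutanoate
Conditions: Me3S+ I−, NaH, DMSO/THF 1:1, −10 → 0 °C
Reagents that add atoms: trimethylsulfonium iodide, C[S+](C)C.[I-] (delivers CH2 = C10)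
Why: Corey–Chaykovsky 1,2-epoxidation of the enone C=O. The new stereocentre C8 is set by polar Felkin–Anh attack of the ylide anti to the C7–O(acyl) bond, giving (8R). The oxirane O becomes C8–OH.

**Step 7**
Reactants: 7
Product: 8 (3R,4S)-3-(acetoxymethyl)-3-hydroxyhepta-1,6-dien-4-yl 3-methylbutanoate
Conditions: CsOAc (3 equiv), AcOH (3 equiv), 18-crown-6 (10 mol%), DMF, 60 °C
Reagents that add atoms: cesium acetate, CC(=O)[O-].[Cs+]
Why: SN2 opening at the primary oxirane carbon C10; no bond to C8 is broken, so its configuration is retained. The AcOH buffer protonates the tertiary alkoxide to suppress 1,2-acyl migration.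

**Step 8**
Reactants: 8
Product: 9 (1S,2R)-2-(acetoxymethyl)-2-hydroxycyclopent-3-en-1-yl 3-methylbutanoate
Conditions: Grubbs II (5 mol%), CH2Cl2 (0.01 M), 40 °C
Reagents that add atoms: none (ethylene lost)
Why: Ring-closing metathesis of the 1,6-diene forms the C5=C9 cyclopentene; no stereocentre is touched.

**Step 9**
Reactants: 10 3-(dimethylamino)acrolein
Product: 11 [2-formyl-3-(dimethylamino)prop-2-en-1-yl] acetate
Conditions: (CH2O)n, Ac2O, AcOH, 60 °C
Reagents that add atoms: paraformaldehyde, C=O; acetic anhydride, CC(=O)OC(C)=O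
Why: The nucleophilic α-carbon of the enaminal is acetoxymethylated (Blanc/Mannich-type), installing C11.

**Step 10**
Reactants: 9 (1 equiv), 11 (2.5 equiv)
Product: 12 cyclobutane adduct (cis-fused bicyclo[3.2.0]heptane; C1 bears NMe2, C4 is quaternary with CHO and CH2OAc; C1/C4 configuration left undefined)
Conditions: hν (300 nm, Rayonet), MeCN, 0 °C, 12 h
Reagents that add atoms: none
Why: Proposed new method: the excited push–pull enaminal adds to the C5=C9 alkene to give a 1,4-biradical that closes to the donor (NMe2)–acceptor (CHO) cyclobutane. This is an intermolecular aza-de Mayo [2+2]; the closest known reactions are the de Mayo reaction and the intramolecular vinylogous-amide [2+2]/retro-Mannich. The enaminal approaches the face syn to the small C8–OH and anti to the C10 and C7-OiVal groups, so C1 ends up down at C9 and C4 down at C5 (cis fusion).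

**Step 11**
Reactants: 12
Product: 13 cyclic N,O-aminal (1-dimethylamino-dihydropyran fused to the cyclopentane; C1 anomeric mixture)
Conditions: MgBr2·OEt2 (10 mol%), CH2Cl2, 25 °C, 2 h
Reagents that add atoms: none (isomerisation)
Why: Retro-Mannich heterolysis of the D–A cyclobutane bond C1–C4 gives iminium/enolate, and 6-membered O-closure of the enolate oxygen onto C1 gives the pyran with the C3=C4 enol ether and C4–CH2OAc. C5 and C9 keep their configuration.

**Step 12**
Reactants: 13
Product: 14 acylal (1β-isovaleryloxy; saturated at C5–C6)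
Conditions: (i) iPrCH2COCl (1.05 equiv), CH2Cl2, −40 °C, 15 min; (ii) Bu4N+ iPrCH2CO2− (2 equiv), −40 → 0 °C
Reagents that add atoms: tetrabutylammonium isovalerate, CC(C)CC(=O)[O-].CCCC[N+](CCCC)(CCCC)CCCC (the acyl chloride leaves as N,N-dimethyl-3-methylbutanamide)
Why: N-Acylation of the aminal expels the amide to give an oxocarbenium/α-chloro ether. Carboxylate capture occurs under anomeric control with axial (β) delivery, giving the natural C1 (S) configuration. The tertiary C8–OH is unreactive at −40 °C without base.

**Step 13**
Reactants: 14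
Product: 15 target, 10-acetoxyvaltrathydrin
Conditions: graphite anode / Pt cathode, 3 mA constant current, nBu4NPF6 (0.1 M), 2,6-lutidine (3 equiv), CH2Cl2/HFIP 9:1, 0 °C, undivided cell, ~2.2 F/mol
Reagents that add atoms: none (H2 evolved)
Why: Proposed new method: anodic oxidation of the enol ether C3=C4 gives a radical cation that loses the tertiary allylic C5–H to lutidine. The resulting C5/C3 allyl radical is oxidised again to the vinylogous oxocarbenium (O2+=C3–C4=C5), which loses H6 to give the conjugated 3,4:5,6-diene, while H+ is reduced to H2 at the cathode. The closest known reactions are anodic allylic deprotonation of enol ethers and electrochemical desaturation. The transient C5 stereocentre is removed by design, and the acylal, acetates and isovalerates are inert at this potential.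

## Compound list
1 | (R)-glycidol | OC[C@@H]1CO1 | starting material
2 | (S)-pent-4-ene-1,2-diol | C=CC[C@H](O)CO | intermediate
3 | (S)-2-hydroxypent-4-enoic acid | OC(=O)[C@@H](O)CC=C | intermediate
4 | (S)-2-hydroxy-N-methoxy-N-methylpent-4-enamide | CON(C)C(=O)[C@@H](O)CC=C | intermediate
5 | (S)-1-[methoxy(methyl)amino]-1-oxopent-4-en-2-yl 3-methylbutanoate | CON(C)C(=O)[C@@H](OC(=O)CC(C)C)CC=C | intermediate
6 | (S)-3-oxohepta-1,6-dien-4-yl 3-methylbutanoate | C=CC(=O)[C@@H](OC(=O)CC(C)C)CC=C | intermediate
7 | (S)-1-[(R)-2-vinyloxiran-2-yl]but-3-en-1-yl 3-methylbutanoate | C=CC[C@H](OC(=O)CC(C)C)[C@@]1(C=C)CO1 | intermediate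
8 | (3R,4S)-3-(acetoxymethyl)-3-hydroxyhepta-1,6-dien-4-yl 3-methylbutanoate | C=CC[C@H](OC(=O)CC(C)C)[C@@](O)(C=C)COC(C)=O | intermediate
9 | (1S,2R)-2-(acetoxymethyl)-2-hydroxycyclopent-3-en-1-yl 3-methylbutanoate | C1=C[C@@](O)(COC(C)=O)[C@@H](OC(=O)CC(C)C)C1 | intermediate
10 | 3-(dimethylamino)acrolein | CN(C)/C=C/C=O | starting material
11 | 2-formyl-3-(dimethylamino)prop-2-en-1-yl acetate | CN(C)C=C(COC(C)=O)C=O | intermediate
12 | cis-fused cyclobutane adduct (C1, C4 undefined) | CC(=O)OC[C@@]1(O)[C@@H](OC(=O)CC(C)C)C[C@@H]2C(COC(C)=O)(C=O)C(N(C)C)[C@H]12 | intermediate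
13 | cyclic N,O-aminal (C1 undefined) | CC(=O)OC[C@@]1(O)[C@@H](OC(=O)CC(C)C)C[C@@H]2C(COC(C)=O)=COC(N(C)C)[C@H]12 | intermediate
14 | 5,6-dihydro acylal | CC(=O)OC[C@@]1(O)[C@@H](OC(=O)CC(C)C)C[C@@H]2C(COC(C)=O)=CO[C@@H](OC(=O)CC(C)C)[C@H]12 | intermediate
15 | 10-acetoxyvaltrathydrin | CC(=O)OCC1=CO[C@@H](OC(=O)CC(C)C)[C@H]2C1=C[C@H](OC(=O)CC(C)C)[C@]2(O)COC(C)=O | target

## Totals
- **Total steps:** 13.
- **Longest linear sequence:** 12 steps (1–8, then 10–13). Step 9 is a parallel preparation of reagent 11.

## Three steps most likely to fail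
1. **Step 13 (proposed new electrolysis).** The product diene is more oxidisable than the substrate, and C11–H2 deprotonation competes with C5–H.
   *Fallback (known chemistry, different approach):* put a C6 handle in early. Oxidise cyclopentene 9 at the allylic C6 with SeO2, carry the 6-hydroxy compound through steps 10–12, and finish with Burgess-reagent syn-dehydration toward H5. No electrolysis is needed.
2. **Step 10 (intermolecular photocycloaddition, with Step 11 ring-opening).** Yield and regiochemistry (C1–C9/C4–C5 versus the reverse) are uncertain, and C9 could epimerise through the iminium/enamine in Step 11.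
   *Fallback:* make the cycloaddition intramolecular with a temporary tether. Link C8–OH to the enal β-oxygen as a methylene acetal, irradiate, then cleave the acetal to free C8–OH and the C1 lactol for isovalerylation.
3. **Step 6 (Felkin-controlled Corey–Chaykovsky on an α-acyloxy vinyl ketone).** The basic ylide may epimerise C7, and the diastereoselectivity at C8 may be poor.
   *Fallback:* use a chelation-controlled route instead. Convert the PMB ether of amide 4 with Bu3SnCH2OBn/BuLi to the α,α′-dioxygenated ketone, then add vinylMgBr/MgBr2 (this gives 3R,4S directly). Swap the protecting groups (PMB → isovalerate, Bn → acetate) to rejoin the route at 8.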